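Ring A of the benzofuran is opened at C3a–C4. C4–C7 then become a four-carbon chain on the furan carbon destined to be C7a, with C4 as a carboxylic acid, C5 already prenylated and C6 already a methyl enol ether. The key step exploits the single free β-carbon of the furan (future C3a): acetic anhydride and sodium acetate turn the acid into a dienylketene that closes onto it, creating the C3a–C4 bond, ring A and the C4/C6 oxygen differentiation in one operation. The precursor is an (E)-3-methoxy-2-prenylbut-2-enoic acid bearing at its own C4 a 5-aryl-4-cyanofuran-2-yl ring. The nitrile (future formyl carbon) and the aryl allyl ethers are spectators.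

Key step: step 10

Remark: locants C2–C7a refer to the benzofuran numbering of the target. The C3 carbon is carried as a nitrile (inert to ester hydrolysis, reduced to the aldehyde in one step) and the resorcinol hydroxyls as allyl ethers (stable to acid, removed without acid). Compounds 1, 3, 5, 9 and 13 are assumed to be purchased.

Step 1
Reactants: 1 methyl 2,4-dihydroxybenzoate
Product: 2 methyl 2,4-bis(allyloxy)benzoate
Conditions: allyl bromide, K2CO3, DMF, 60 °C
Reagents that add atoms: allyl bromide C=CCBr
Why: Williamson etherification of both phenols should go to completion in warm DMF, which is needed for the hydrogen-bonded 2-hydroxyl, and installs ethers that tolerate every acid, base and hydride step that follows.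

Step 2
Reactants: 2 methyl 2,4-bis(allyloxy)benzoate; 3 acetonitrile
Product: 4 3-[2,4-bis(allyloxy)phenyl]-3-oxopropanenitrile
Conditions: 3, n-BuLi, THF, −78 °C; then 2, −78 → 0 °C; dilute HCl work-up
Reagents that add atoms: none
Why: Claisen-type acylation of lithioacetonitrile by the aryl ester should stop at the β-ketonitrile because the product is deprotonated at once by the second equivalent of the anion.

Step 3
Reactants: 4 3-[2,4-bis(allyloxy)phenyl]-3-oxopropanenitrile; 5 methyl (E)-4-bromo-3-methoxybut-2-enoate
Product: 6 methyl (E)-6-[2,4-bis(allyloxy)phenyl]-5-cyano-3-methoxy-6-oxohex-2-enoate (racemic)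
Conditions: K2CO3, acetone, rt
Reagents that add atoms: none
Why: SN2 C-alkylation of the soft β-ketonitrile enolate at the allylic bromide is the only reasonable pathway because the second carbonyl of the four-carbon unit is masked as its methyl enol ether; the new stereocentre is racemic and disappears in step 4.

Step 4
Reactants: 6 methyl (E)-6-[2,4-bis(allyloxy)phenyl]-5-cyano-3-methoxy-6-oxohex-2-enoate
Product: 7 methyl 2-{5-[2,4-bis(allyloxy)phenyl]-4-cyanofuran-2-yl}acetate
Conditions: TsOH·H2O (cat.), PhMe, 90 °C
Reagents that add atoms: none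
Why: Paal–Knorr-type cyclodehydration, in which protonation of the β-methoxyacrylate unmasks the 1,4-dicarbonyl as an oxocarbenium ion, the aroyl oxygen closes the five-membered ring and loss of methanol aromatises it, so that aryl, nitrile and acetate side chain end up unambiguously at furan C5, C4 and C2.

Step 5
Reactants: 7 methyl 2-{5-[2,4-bis(allyloxy)phenyl]-4-cyanofuran-2-yl}acetate
Product: 8 2-{5-[2,4-bis(allyloxy)phenyl]-4-cyanofuran-2-yl}acetic acid
Conditions: LiOH, THF–H2O, 0 °C → rt; then 1 M HCl to pH 3
Reagents that add atoms: lithium hydroxide [Li+].[OH-]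
Why: Saponification of the unhindered alkyl ester should be clean because the only other acyl-type group, the furan nitrile, is inert to cold aqueous LiOH.

Step 6
Reactants: 8 2-{5-[2,4-bis(allyloxy)phenyl]-4-cyanofuran-2-yl}acetic acid; 9 Meldrum's acid (2,2-dimethyl-1,3-dioxane-4,6-dione)
Product: 12 2-(trimethylsilyl)ethyl 4-{5-[2,4-bis(allyloxy)phenyl]-4-cyanofuran-2-yl}-3-oxobutanoate, via acyl Meldrum's acid 10 (not isolated), via acylketene 11 (not isolated)
Conditions: 9, DCC, DMAP, CH2Cl2, 0 °C → rt; then Me3SiCH2CH2OH, PhMe, 90 °C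
Reagents that add atoms: 2-(trimethylsilyl)ethanol C[Si](C)(C)CCO
Why: C-acylation of Meldrum's acid by the carbodiimide-activated arylacetic acid, followed by thermal fragmentation to an acylketene that the alcohol traps, is the standard two-carbon homologation of an acid to a β-keto ester and here delivers an ester that fluoride can cleave.

Step 7
Reactants: 12 2-(trimethylsilyl)ethyl 4-{5-[2,4-bis(allyloxy)phenyl]-4-cyanofuran-2-yl}-3-oxobutanoate; 13 1-bromo-3-methylbut-2-ene (prenyl bromide)
Product: 14 2-(trimethylsilyl)ethyl 4-{5-[2,4-bis(allyloxy)phenyl]-4-cyanofuran-2-yl}-2-(3-methylbut-2-enyl)-3-oxobutanoate (racemic)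
Conditions: K2CO3, acetone, rt
Reagents that add atoms: none
Why: C-alkylation of the β-keto ester enolate with the soft allylic bromide should occur only at the doubly activated carbon, the furylmethylene protons being far less acidic; the stereocentre is racemic and is removed in step 8.

Step 8
Reactants: 14 2-(trimethylsilyl)ethyl 4-{5-[2,4-bis(allyloxy)phenyl]-4-cyanofuran-2-yl}-2-(3-methylbut-2-enyl)-3-oxobutanoate
Product: 15 2-(trimethylsilyl)ethyl (E)-4-{5-[2,4-bis(allyloxy)phenyl]-4-cyanofuran-2-yl}-3-methoxy-2-(3-methylbut-2-enyl)but-2-enoate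
Conditions: Cs2CO3, Me2SO4, DMF, 0 °C → rt
Reagents that add atoms: dimethyl sulfate COS(=O)(=O)OC
Why: O-alkylation of a β-keto ester enolate, in which a hard methylating agent, a weakly coordinating cation and a dipolar aprotic solvent favour attack through oxygen of the fully substituted enolate, and the extended free enolate should give mainly the (E)-enol ether with the ester cis to the furylmethylene group.

Step 9
Reactants: 15 2-(trimethylsilyl)ethyl (E)-4-{5-[2,4-bis(allyloxy)phenyl]-4-cyanofuran-2-yl}-3-methoxy-2-(3-methylbut-2-enyl)but-2-enoate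
Product: 16 (E)-4-{5-[2,4-bis(allyloxy)phenyl]-4-cyanofuran-2-yl}-3-methoxy-2-(3-methylbut-2-enyl)but-2-enoic acid
Conditions: TBAF, THF, 0 °C → rt; then cold 0.5 M HCl
Reagents that add atoms: none
Why: Fluoride-induced β-elimination of the 2-(trimethylsilyl)ethyl ester frees the hindered β-methoxyacrylic acid without hydroxide, so that the enol ether, the nitrile and the allyl ethers should remain untouched.

Step 10
Reactants: 16 (E)-4-{5-[2,4-bis(allyloxy)phenyl]-4-cyanofuran-2-yl}-3-methoxy-2-(3-methylbut-2-enyl)but-2-enoic acid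
Product: 20 2-[2,4-bis(allyloxy)phenyl]-3-cyano-6-methoxy-5-(3-methylbut-2-enyl)benzofuran-4-yl acetate, via mixed acetic anhydride 17 (not isolated), via dienylketene 18 (not isolated), via 4-hydroxybenzofuran-3-carbonitrile 19 (not isolated)
Conditions: Ac2O, NaOAc, 120 °C
Reagents that add atoms: acetic anhydride CC(=O)OC(C)=O
Why: Acetic anhydride converts acid 16 into mixed anhydride 17, from which acetate removes a furylmethylene proton (the future C7–H) while the acetate group leaves, giving dienylketene 18 in which the ketene carbon is the future C4. Thermal disrotatory six-electron electrocyclization of 18 joins that carbon to the unsubstituted furan β-carbon (C3a) and closes the six-membered ring A; tautomerization of the resulting cyclohexadienone gives phenol 19, which is acetylated to 20. The closest known reaction type is the acetic anhydride–sodium acetate benzannulation of 4-aryl- and 4-furylbutenoic acids to naphthyl and benzofuranyl acetates, and a polar 6-exo-trig Friedel–Crafts acylation of the same carbon by 17 would converge on the same product. No stereocentre is formed. The step needs site selectivity, secured because the furan has only one free position, and the right reach of the chain, secured by the (E)-geometry of 16 (carboxyl cis to the furylmethylene group); in the ketene manifold the C5–C6 bond is single and the C6=C7 geometry can correct itself through reversible ketene formation. Because C6 already carries its methyl ether, the C4 and C6 oxygens emerge differentiated as acetate and methyl ether.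

Step 11
Reactants: 20 2-[2,4-bis(allyloxy)phenyl]-3-cyano-6-methoxy-5-(3-methylbut-2-enyl)benzofuran-4-yl acetate
Product: 22 2-[2,4-bis(allyloxy)phenyl]-4-hydroxy-6-methoxy-5-(3-methylbut-2-enyl)benzofuran-3-carbaldehyde, via aldimine 21 (not isolated)
Conditions: i-Bu2AlH, CH2Cl2, −78 → 0 °C; then cold 1 M HCl, THF
Reagents that add atoms: water O
Why: i-Bu2AlH reductively cleaves the aryl acetate and adds a single hydride to the nitrile, giving an N-aluminated aldimine that resists further reduction at low temperature and is hydrolysed to the aldehyde by the cold acidic work-up (partial reduction of a nitrile), which should leave the allyl ethers and the prenyl group intact.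

Step 12
Reactants: 22 2-[2,4-bis(allyloxy)phenyl]-4-hydroxy-6-methoxy-5-(3-methylbut-2-enyl)benzofuran-3-carbaldehyde
Product: 23 2-(2,4-dihydroxyphenyl)-4-hydroxy-6-methoxy-5-(3-methylbut-2-enyl)benzofuran-3-carbaldehyde (the target)
Conditions: Pd(PPh3)4 (cat.), K2CO3, MeOH, 50 °C
Reagents that add atoms: none
Why: Zerovalent palladium ionises each aryl allyl ether to a π-allyl complex that methoxide captures (Tsuji–Trost deallylation), which should free both phenols under mildly basic conditions that cannot cyclise the prenyl group onto the neighbouring C4 hydroxyl or acetalise the aldehyde.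

Compound list
1 | methyl 2,4-dihydroxybenzoate | COC(=O)c1ccc(O)cc1O | starting material
2 | methyl 2,4-bis(allyloxy)benzoate | COC(=O)c1ccc(OCC=C)cc1OCC=C | intermediate
3 | acetonitrile | CC#N | starting material
4 | 3-[2,4-bis(allyloxy)phenyl]-3-oxopropanenitrile | N#CCC(=O)c1ccc(OCC=C)cc1OCC=C | intermediate
5 | methyl (E)-4-bromo-3-methoxybut-2-enoate | COC(=O)/C=C(/OC)CBr | starting material
6 | methyl (E)-6-[2,4-bis(allyloxy)phenyl]-5-cyano-3-methoxy-6-oxohex-2-enoate (racemic) | COC(=O)/C=C(/OC)CC(C#N)C(=O)c1ccc(OCC=C)cc1OCC=C | intermediate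
7 | methyl 2-{5-[2,4-bis(allyloxy)phenyl]-4-cyanofuran-2-yl}acetate | COC(=O)Cc1cc(C#N)c(-c2ccc(OCC=C)cc2OCC=C)o1 | intermediate
8 | 2-{5-[2,4-bis(allyloxy)phenyl]-4-cyanofuran-2-yl}acetic acid | OC(=O)Cc1cc(C#N)c(-c2ccc(OCC=C)cc2OCC=C)o1 | intermediate
9 | Meldrum's acid (2,2-dimethyl-1,3-dioxane-4,6-dione) | CC1(C)OC(=O)CC(=O)O1 | starting material
10 | 5-(2-{5-[2,4-bis(allyloxy)phenyl]-4-cyanofuran-2-yl}-1-hydroxyethylidene)-2,2-dimethyl-1,3-dioxane-4,6-dione (acyl Meldrum's acid, formed in the flask) | CC1(C)OC(=O)C(=C(O)Cc2cc(C#N)c(-c3ccc(OCC=C)cc3OCC=C)o2)C(=O)O1 | intermediate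
11 | 4-{5-[2,4-bis(allyloxy)phenyl]-4-cyanofuran-2-yl}but-1-ene-1,3-dione (acylketene, formed in the flask) | O=C=CC(=O)Cc1cc(C#N)c(-c2ccc(OCC=C)cc2OCC=C)o1 | intermediate
12 | 2-(trimethylsilyl)ethyl 4-{5-[2,4-bis(allyloxy)phenyl]-4-cyanofuran-2-yl}-3-oxobutanoate | C[Si](C)(C)CCOC(=O)CC(=O)Cc1cc(C#N)c(-c2ccc(OCC=C)cc2OCC=C)o1 | intermediate
13 | 1-bromo-3-methylbut-2-ene (prenyl bromide) | CC(C)=CCBr | starting material
14 | 2-(trimethylsilyl)ethyl 4-{5-[2,4-bis(allyloxy)phenyl]-4-cyanofuran-2-yl}-2-(3-methylbut-2-enyl)-3-oxobutanoate (racemic) | C[Si](C)(C)CCOC(=O)C(CC=C(C)C)C(=O)Cc1cc(C#N)c(-c2ccc(OCC=C)cc2OCC=C)o1 | intermediate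
15 | 2-(trimethylsilyl)ethyl (E)-4-{5-[2,4-bis(allyloxy)phenyl]-4-cyanofuran-2-yl}-3-methoxy-2-(3-methylbut-2-enyl)but-2-enoate | C[Si](C)(C)CCOC(=O)/C(CC=C(C)C)=C(/OC)Cc1cc(C#N)c(-c2ccc(OCC=C)cc2OCC=C)o1 | intermediate
16 | (E)-4-{5-[2,4-bis(allyloxy)phenyl]-4-cyanofuran-2-yl}-3-methoxy-2-(3-methylbut-2-enyl)but-2-enoic acid | OC(=O)/C(CC=C(C)C)=C(/OC)Cc1cc(C#N)c(-c2ccc(OCC=C)cc2OCC=C)o1 | intermediate
17 | acetic (E)-4-{5-[2,4-bis(allyloxy)phenyl]-4-cyanofuran-2-yl}-3-methoxy-2-(3-methylbut-2-enyl)but-2-enoic anhydride (formed in the flask) | CC(=O)OC(=O)/C(CC=C(C)C)=C(/OC)Cc1cc(C#N)c(-c2ccc(OCC=C)cc2OCC=C)o1 | intermediate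
18 | (3E)-4-{5-[2,4-bis(allyloxy)phenyl]-4-cyanofuran-2-yl}-3-methoxy-2-(3-methylbut-2-enyl)buta-1,3-dien-1-one (dienylketene, furan cis to the ketene-bearing carbon, formed in the flask) | O=C=C(CC=C(C)C)/C(OC)=C\c1cc(C#N)c(-c2ccc(OCC=C)cc2OCC=C)o1 | intermediate
19 | 2-[2,4-bis(allyloxy)phenyl]-4-hydroxy-6-methoxy-5-(3-methylbut-2-enyl)benzofuran-3-carbonitrile (formed in the flask) | COc1cc2oc(-c3ccc(OCC=C)cc3OCC=C)c(C#N)c2c(O)c1CC=C(C)C | intermediate
20 | 2-[2,4-bis(allyloxy)phenyl]-3-cyano-6-methoxy-5-(3-methylbut-2-enyl)benzofuran-4-yl acetate | COc1cc2oc(-c3ccc(OCC=C)cc3OCC=C)c(C#N)c2c(OC(C)=O)c1CC=C(C)C | intermediate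
21 | 2-[2,4-bis(allyloxy)phenyl]-3-(iminomethyl)-6-methoxy-5-(3-methylbut-2-enyl)benzofuran-4-ol (aldimine, present as its aluminium derivative until work-up) | COc1cc2oc(-c3ccc(OCC=C)cc3OCC=C)c(C=N)c2c(O)c1CC=C(C)C | intermediate
22 | 2-[2,4-bis(allyloxy)phenyl]-4-hydroxy-6-methoxy-5-(3-methylbut-2-enyl)benzofuran-3-carbaldehyde | COc1cc2oc(-c3ccc(OCC=C)cc3OCC=C)c(C=O)c2c(O)c1CC=C(C)C | intermediate
23 | 2-(2,4-dihydroxyphenyl)-4-hydroxy-6-methoxy-5-(3-methylbut-2-enyl)benzofuran-3-carbaldehyde | COc1cc2oc(-c3ccc(O)cc3O)c(C=O)c2c(O)c1CC=C(C)C | target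

Total step count: 12. Longest linear sequence: 12 steps (1 to 23).

Steps most likely to fail

Step 10. The chain of 16 has its double bond in conjugation with the acid and not with the furan, so ketene formation depends on removal of a furylmethylene proton from the mixed anhydride. If that deprotonation is slow, the anhydride may be consumed by other pathways or the chain may isomerise without closing. The fallback sets out from 16 and replaces the pericyclic closure by a cationic one. Trifluoroacetic anhydride in CH2Cl2 at 0 °C should give the mixed trifluoroacetic anhydride F1, whose acyl carbon is held next to the free furan β-carbon by the (E)-geometry and should acylate it in an intramolecular Friedel–Crafts reaction. Enolization and a bicarbonate work-up would give phenol 19, this time isolated. Reduction of 19 with i-Bu2AlH under the conditions of step 11 brings the sequence back to the route at 22.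

Step 8. Methylation may occur on carbon to give a quaternary centre, the enol ether may form towards the furylmethylene side, or the double-bond geometry may be poorly controlled. A geometrical isomer would still be usable in step 10 through the ketene pathway, but not in a direct acylation. The fallback sets out from 14 and forms the enol ether under acid and equilibrium control. Trimethyl orthoformate and catalytic TsOH in methanol should convert the ketone into the dimethyl ketal F2, which on warming loses methanol towards the ester-conjugated position. C-Methylation is impossible under these conditions, and the sequence returns to the route at 15.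

Step 4. The enol ether may be hydrolysed without ring closure, or an oxygen nucleophile may add to the nitrile and divert the material to an aminofuran. The fallback sets out from 4 and builds the furan under base. Alkylation with ethyl 4-bromobut-2-ynoate and K2CO3 in acetone should give ethyl 6-[2,4-bis(allyloxy)phenyl]-5-cyano-6-oxohex-2-ynoate F3. Its enolate oxygen should add 5-exo-dig to the ynoate, and isomerisation of the alkylidene dihydrofuran would give ethyl 2-{5-[2,4-bis(allyloxy)phenyl]-4-cyanofuran-2-yl}acetate F4. Saponification with LiOH as in step 5 returns to the route at 8.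

Further compounds
F1 | step 10 | (E)-4-{5-[2,4-bis(allyloxy)phenyl]-4-cyanofuran-2-yl}-3-methoxy-2-(3-methylbut-2-enyl)but-2-enoic trifluoroacetic anhydride | O=C(OC(=O)C(F)(F)F)/C(CC=C(C)C)=C(/OC)Cc1cc(C#N)c(-c2ccc(OCC=C)cc2OCC=C)o1
F2 | step 8 | 2-(trimethylsilyl)ethyl 4-{5-[2,4-bis(allyloxy)phenyl]-4-cyanofuran-2-yl}-3,3-dimethoxy-2-(3-methylbut-2-enyl)butanoate (racemic) | C[Si](C)(C)CCOC(=O)C(CC=C(C)C)C(OC)(OC)Cc1cc(C#N)c(-c2ccc(OCC=C)cc2OCC=C)o1
F3 | step 4 | ethyl 6-[2,4-bis(allyloxy)phenyl]-5-cyano-6-oxohex-2-ynoate (racemic) | CCOC(=O)C#CCC(C#N)C(=O)c1ccc(OCC=C)cc1OCC=C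
F4 | step 4 | ethyl 2-{5-[2,4-bis(allyloxy)phenyl]-4-cyanofuran-2-yl}acetate | CCOC(=O)Cc1cc(C#N)c(-c2ccc(OCC=C)cc2OCC=C)o1
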